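**Strategy.** The route rests on cutting the dihydropyranone (ring atoms O1, C2(=O), C3=C4, C5(Me), C6) at C2–C3 and C5–C6. The ring's C3–C4–C5 unit is treated at the alkyne level as a but-1-yne 1,3-dianion equivalent. In one flask an axially chiral allenylstannane adds by SE2′ to an α-branched glyoxal monoacetal (C5–C6, both stereocentres), and the alkyne terminus thus freed is carboxylated with CO2 (C2–C3). The precursors (an allene, an aldehyde and CO2) bear no resemblance to a lactone; cis-semihydrogenation then closes the ring. Two palladium-free copper-mediated alkenyl–alkenyl unions, a Marshall–Tamaru propargylation and an Evans aldol complete the chain; the C8 ketone is unveiled last.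

Key step: step 3

Remark: chain positions are numbered as in the target acid (C1 = CO2H to C19). The carbinol configuration created at C8 in step 25 is immaterial, because step 29 oxidises that centre.

Remark: aldehyde 4 is sold as an aqueous solution and is assumed to be dried azeotropically before use. In steps 7 and 23 the catalyst antipode is the one expected to give the stated configuration.

**West fragment (lactone alkenylstannane)**

Step 1
Reactants: 1 (S)-but-3-yn-2-ol
Product: 2 (S)-but-3-yn-2-yl methanesulfonate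
Conditions: MsCl, Et3N, CH2Cl2, −78 to 0 °C
Reagents that add atoms: methanesulfonyl chloride CS(=O)(=O)Cl
Why: O-sulfonylation leaves the carbinol configuration untouched and installs the leaving group for the SN2′ step.

Step 2
Reactants: 2 (S)-but-3-yn-2-yl methanesulfonate
Product: 3 (M)-tributyl(buta-1,2-dien-1-yl)stannane
Conditions: Bu3SnH, LDA, THF, −78 °C; CuBr·SMe2; then 2, −78 °C
Reagents that add atoms: tributyltin hydride CCCC[SnH](CCCC)CCCC
Why: Stannylcuprate displacement of a propargylic mesylate is an anti SN2′ process, so the carbinol chirality should be transferred to the M allene axis.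

Step 3
Reactants: 4 2,2-dimethoxyacetaldehyde and 3 (M)-tributyl(buta-1,2-dien-1-yl)stannane
Product: 7 (4S,5R)-5-hydroxy-6,6-dimethoxy-4-methylhex-2-ynoic acid, via magnesium alkoxide 5 (not isolated), via alkynylmagnesium bromide 6 (not isolated)
Conditions: MgBr2·OEt2, CH2Cl2, −23 °C; then THF, EtMgBr (3.5 equiv), 0 °C to rt; then CO2 (1 atm), 0 °C; aq. citric acid
Reagents that add atoms: carbon dioxide O=C=O
Why: MgBr2 chelates the α-methoxy aldehyde and the allenylstannane attacks through an open, antiperiplanar anti-SE2′ transition state, forming the C5–C6 bond of the future pyranone and releasing Bu3SnBr; EtMgBr then metallates the alkyne terminus thus freed, and the alkynyl Grignard adds to CO2, forming the C2–C3 bond. The closest known reaction types are the Lewis-acid-promoted SE2′ propargylation of aldehydes by chiral allenylstannanes and the carboxylation of alkynylmagnesium halides. No ring is closed here; the δ-hydroxy-ynoic acid is the acyclic precursor that lactonises in step 4. C5 (methyl-bearing) is set by the M axis of 3 through stereospecific anti attack, and C6 (carbinol) by the syn topicity that α-branched aldehydes show in this open transition state. The step needs γ-attack of the stannane (propargyl, not allenyl, product), which the SE2′ mechanism secures, and C- rather than O-carboxylation, which is secured because the magnesium alkyl carbonate formed at oxygen reverts to the alcohol on acidic work-up.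

Step 4
Reactants: 7 (4S,5R)-5-hydroxy-6,6-dimethoxy-4-methylhex-2-ynoic acid
Product: 9 (5S,6R)-6-(dimethoxymethyl)-5-methyl-5,6-dihydro-2H-pyran-2-one, via cis-hydroxy acid 8 (not isolated)
Conditions: H2 (1 atm), Pd/CaCO3–Pb(OAc)2 (Lindlar catalyst), quinoline, EtOAc, rt; filter; PPTS (cat.), CH2Cl2, rt
Reagents that add atoms: none
Why: Lindlar cis-semihydrogenation places the carboxyl group cis to C5, so acid-catalysed 6-exo-trig lactonisation should close the pyranone without touching either stereocentre.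

Step 5
Reactants: 9 (5S,6R)-6-(dimethoxymethyl)-5-methyl-5,6-dihydro-2H-pyran-2-one
Product: 10 (2R,3S)-3-methyl-6-oxo-3,6-dihydro-2H-pyran-2-carbaldehyde
Conditions: CF3CO2H–H2O (9:1), CHCl3, 0 °C; used crude
Reagents that add atoms: water O
Why: Acid-catalysed acetal hydrolysis unmasks the formyl group under non-basic conditions that should not epimerise the α-acyloxy centre.

Step 6
Reactants: 10 (2R,3S)-3-methyl-6-oxo-3,6-dihydro-2H-pyran-2-carbaldehyde
Product: 11 (5S,6R)-5-methyl-6-[(E)-2-(tributylstannyl)ethenyl]-5,6-dihydro-2H-pyran-2-one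
Conditions: CrCl2 (10 equiv), Bu3SnCHBr2, LiI, THF–DMF, 0 °C to rt, dark
Reagents that add atoms: tributyl(dibromomethyl)stannane CCCC[Sn](CCCC)(CCCC)C(Br)Br
Why: Hodgson (Takai-type) olefination through a geminal dichromium species should give the (E)-alkenylstannane under neutral, divalent-chromium conditions that spare the enoate and the α-centre.

**Middle fragment and its union with the lactone**

Step 7
Reactants: 12 3-methylidenedihydrofuran-2(3H)-one
Product: 13 (R)-3-methyldihydrofuran-2(3H)-one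
Conditions: H2 (100 atm), Ru(OAc)2[(S)-BINAP] (0.5 mol %), CH2Cl2, 50 °C
Reagents that add atoms: none
Why: Noyori-type asymmetric hydrogenation of the exocyclic enoate sets C15 by catalyst control.

Step 8
Reactants: 13 (R)-3-methyldihydrofuran-2(3H)-one
Product: 14 (3R)-3-methyltetrahydrofuran-2-ol (anomer mixture)
Conditions: i-Bu2AlH (1.1 equiv), CH2Cl2, −78 °C; Rochelle salt
Reagents that add atoms: none
Why: Half-reduction of a γ-lactone stops at the lactol because the tetrahedral aluminate is stable at −78 °C.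

Step 9
Reactants: 14 (3R)-3-methyltetrahydrofuran-2-ol
Product: 15 (R,Z)-5-iodo-3-methylhept-4-en-1-ol
Conditions: Ph3P(n-Pr)Br, n-BuLi, THF, 0 °C; I2, −78 °C; NaN(SiMe3)2, −20 °C; then 14, −78 °C to rt
Reagents that add atoms: propyltriphenylphosphonium bromide CCC[P+](c1ccccc1)(c1ccccc1)c1ccccc1.[Br-]; iodine II
Why: Stork–Zhao-type Wittig olefination of the open hydroxy-aldehyde form with the α-iodo ylide should give the trisubstituted iodoalkene with iodine cis to the chain, which is the geometry needed for 16Z.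

Step 10
Reactants: 15 (R,Z)-5-iodo-3-methylhept-4-en-1-ol and 11 (5S,6R)-5-methyl-6-[(E)-2-(tributylstannyl)ethenyl]-5,6-dihydro-2H-pyran-2-one
Product: 16 (5S,6S)-6-[(1E,3Z,5R)-3-ethyl-7-hydroxy-5-methylhepta-1,3-dien-1-yl]-5-methyl-5,6-dihydro-2H-pyran-2-one
Conditions: Cu(O2C-2-thienyl) (CuTC, 1.5 equiv), NMP, 0 °C
Reagents that add atoms: none
Why: Liebeskind coupling with a monovalent copper carboxylate joins alkenyl iodide and alkenylstannane with retention of both geometries and without zerovalent palladium, which could ionise the allylic lactone.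

Step 11
Reactants: 16 (5S,6S)-6-[(1E,3Z,5R)-3-ethyl-7-hydroxy-5-methylhepta-1,3-dien-1-yl]-5-methyl-5,6-dihydro-2H-pyran-2-one
Product: 17 (3R,4Z,6E)-5-ethyl-3-methyl-7-[(2S,3S)-3-methyl-6-oxo-3,6-dihydro-2H-pyran-2-yl]hepta-4,6-dienal
Conditions: Dess–Martin periodinane, NaHCO3, CH2Cl2, 0 °C to rt
Reagents that add atoms: none
Why: Dess–Martin oxidation of the primary alcohol is neutral, and the new aldehyde has no α-stereocentre to lose.

Step 12
Reactants: 17 (3R,4Z,6E)-5-ethyl-3-methyl-7-[(2S,3S)-3-methyl-6-oxo-3,6-dihydro-2H-pyran-2-yl]hepta-4,6-dienal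
Product: 18 (5S,6S)-6-[(1E,3Z,5R,7E)-3-ethyl-5-methyl-8-(tributylstannyl)octa-1,3,7-trien-1-yl]-5-methyl-5,6-dihydro-2H-pyran-2-one
Conditions: CrCl2 (10 equiv), Bu3SnCHBr2, LiI, THF–DMF, 0 °C to rt, dark
Reagents that add atoms: tributyl(dibromomethyl)stannane CCCC[Sn](CCCC)(CCCC)C(Br)Br
Why: A second Hodgson olefination should install the (E)-alkenylstannane at C12 under conditions the dienyl lactone tolerates.

**East fragment**

Step 13
Reactants: 19 (R)-3-bromo-2-methylpropan-1-ol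
Product: 20 (R)-(3-bromo-2-methylpropoxy)(tert-butyl)dimethylsilane
Conditions: TBSCl, imidazole, CH2Cl2, rt
Reagents that add atoms: tert-butyldimethylsilyl chloride CC(C)(C)[Si](C)(C)Cl
Why: Silylation masks the hydroxyl for the acetylide and alane steps.

Step 14
Reactants: 20 (R)-(3-bromo-2-methylpropoxy)(tert-butyl)dimethylsilane
Product: 21 (S)-tert-butyldimethyl[(2-methylpent-4-yn-1-yl)oxy]silane
Conditions: LiC≡CH·H2NCH2CH2NH2, DMSO, rt
Reagents that add atoms: lithium acetylide–ethylenediamine complex [Li]C#C.NCCN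
Why: SN2 displacement of the primary bromide leaves C5 untouched; only its descriptor changes, through CIP priority.

Step 15
Reactants: 21 (S)-tert-butyldimethyl[(2-methylpent-4-yn-1-yl)oxy]silane
Product: 23 methyl (S,E)-6-[(tert-butyldimethylsilyl)oxy]-3,5-dimethylhex-2-enoate, via alkenylalane 22 (not isolated)
Conditions: AlMe3 (3 equiv), ZrCp2Cl2 (0.3 equiv), CH2Cl2, 0 °C to rt; then ClCO2Me, 0 °C to rt
Reagents that add atoms: trimethylaluminium C[Al](C)C; methyl chloroformate COC(=O)Cl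
Why: Negishi zirconium-catalysed carboalumination adds methyl and aluminium syn with aluminium at the terminus, and acylation of the alkenylalane with retention should give the (E)-enoate.

Step 16
Reactants: 23 methyl (S,E)-6-[(tert-butyldimethylsilyl)oxy]-3,5-dimethylhex-2-enoate
Product: 24 methyl (S,E)-6-hydroxy-3,5-dimethylhex-2-enoate
Conditions: CSA (cat.), MeOH–CH2Cl2, 0 °C
Reagents that add atoms: none
Why: Acid-catalysed methanolysis removes the primary silyl ether; the (E)-enoate geometry precludes lactonisation.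

Step 17
Reactants: 24 methyl (S,E)-6-hydroxy-3,5-dimethylhex-2-enoate
Product: 25 methyl (S,E)-3,5-dimethyl-6-oxohex-2-enoate
Conditions: Dess–Martin periodinane, NaHCO3, CH2Cl2, 0 °C; used directly
Reagents that add atoms: none
Why: Buffered Dess–Martin oxidation should give the α-methyl aldehyde without epimerisation.

Step 18
Reactants: 25 methyl (S,E)-3,5-dimethyl-6-oxohex-2-enoate and 26 (S)-4-benzyl-3-propionyloxazolidin-2-one
Product: 28 methyl (2E,5S,6R,7S)-8-[(S)-4-benzyl-2-oxooxazolidin-3-yl]-6-hydroxy-3,5,7-trimethyl-8-oxooct-2-enoate, via boron enolate 27 (not isolated)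
Conditions: n-Bu2BOTf, i-Pr2NEt, CH2Cl2, 0 °C; 25, −78 to 0 °C; pH 7 buffer, MeOH, H2O2
Reagents that add atoms: none
Why: Evans syn-aldol through the (Z)-boron enolate and a Zimmerman–Traxler chair sets C6 and C7 by auxiliary control, which overrides the aldehyde's α-centre and should give the all-syn C5–C7 triad.

Step 19
Reactants: 28 methyl (2E,5S,6R,7S)-8-[(S)-4-benzyl-2-oxooxazolidin-3-yl]-6-hydroxy-3,5,7-trimethyl-8-oxooct-2-enoate
Product: 29 methyl (2E,5S,6R,7S)-8-[(S)-4-benzyl-2-oxooxazolidin-3-yl]-6-[(tert-butyldimethylsilyl)oxy]-3,5,7-trimethyl-8-oxooct-2-enoate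
Conditions: TBSOTf, 2,6-lutidine, CH2Cl2, −78 °C
Reagents that add atoms: tert-butyldimethylsilyl trifluoromethanesulfonate CC(C)(C)[Si](C)(C)OS(=O)(=O)C(F)(F)F
Why: Silylation blocks retro-aldol cleavage and keeps C6 at the alcohol level until the last step.

Step 20
Reactants: 29 methyl (2E,5S,6R,7S)-8-[(S)-4-benzyl-2-oxooxazolidin-3-yl]-6-[(tert-butyldimethylsilyl)oxy]-3,5,7-trimethyl-8-oxooct-2-enoate
Product: 30 methyl (2E,5S,6R,7R)-6-[(tert-butyldimethylsilyl)oxy]-8-hydroxy-3,5,7-trimethyloct-2-enoate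
Conditions: LiBH4, MeOH (1 equiv), THF, 0 °C
Reagents that add atoms: none
Why: The imide carbonyl is far more electrophilic than the conjugated, β,β-disubstituted methyl ester, so reductive removal of the auxiliary should be chemoselective.

Step 21
Reactants: 30 methyl (2E,5S,6R,7R)-6-[(tert-butyldimethylsilyl)oxy]-8-hydroxy-3,5,7-trimethyloct-2-enoate
Product: 31 methyl (2E,5S,6R,7S)-6-[(tert-butyldimethylsilyl)oxy]-3,5,7-trimethyl-8-oxooct-2-enoate
Conditions: Dess–Martin periodinane, NaHCO3, CH2Cl2, 0 °C; used directly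
Reagents that add atoms: none
Why: Neutral oxidation gives the C8 aldehyde without epimerising C7.

Step 22
Reactants: 32 ethyl 2-[(tert-butyldimethylsilyl)oxy]acetate
Product: 33 1-[(tert-butyldimethylsilyl)oxy]pent-3-yn-2-one
Conditions: 1-propynyllithium, BF3·OEt2, THF, −78 °C
Reagents that add atoms: 1-propynyllithium [Li]C#CC
Why: Acylation of the alkynylborane-type nucleophile by an ester stops at the ynone because the tetrahedral adduct survives at −78 °C.

Step 23
Reactants: 33 1-[(tert-butyldimethylsilyl)oxy]pent-3-yn-2-one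
Product: 34 (R)-1-[(tert-butyldimethylsilyl)oxy]pent-3-yn-2-ol
Conditions: RuCl[(S,S)-TsDPEN](p-cymene) (1 mol %), i-PrOH, rt
Reagents that add atoms: none
Why: Noyori asymmetric transfer hydrogenation of an alkynyl ketone is catalyst-controlled through the alkyne–arene interaction in the six-membered transition state.

Step 24
Reactants: 34 (R)-1-[(tert-butyldimethylsilyl)oxy]pent-3-yn-2-ol
Product: 35 (R)-1-[(tert-butyldimethylsilyl)oxy]pent-3-yn-2-yl methanesulfonate
Conditions: MsCl, Et3N, CH2Cl2, −78 °C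
Reagents that add atoms: methanesulfonyl chloride CS(=O)(=O)Cl
Why: Mesylation with retention provides the propargylic electrophile for palladium insertion.

Step 25
Reactants: 31 methyl (2E,5S,6R,7S)-6-[(tert-butyldimethylsilyl)oxy]-3,5,7-trimethyl-8-oxooct-2-enoate and 35 (R)-1-[(tert-butyldimethylsilyl)oxy]pent-3-yn-2-yl methanesulfonate
Product: 37 methyl (2E,5S,6R,7R,8R,9S)-6-[(tert-butyldimethylsilyl)oxy]-9-{[(tert-butyldimethylsilyl)oxy]methyl}-8-hydroxy-3,5,7-trimethyldodec-2-en-10-ynoate, via allenylzinc 36 (not isolated)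
Conditions: Pd(OAc)2 (5 mol %), PPh3 (5 mol %), Et2Zn (3 equiv), THF, −78 to −20 °C
Reagents that add atoms: none
Why: In the Marshall–Tamaru propargylation, anti oxidative addition of zerovalent palladium, transmetalation to zinc and a cyclic SE2′ addition transfer the mesylate chirality to C9 with net inversion, anti to the new carbinol.

Step 26
Reactants: 37 methyl (2E,5S,6R,7R,8R,9S)-6-[(tert-butyldimethylsilyl)oxy]-9-{[(tert-butyldimethylsilyl)oxy]methyl}-8-hydroxy-3,5,7-trimethyldodec-2-en-10-ynoate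
Product: 39 methyl (2E,5S,6R,7R,8R,9S,10E)-6-[(tert-butyldimethylsilyl)oxy]-9-{[(tert-butyldimethylsilyl)oxy]methyl}-8-hydroxy-11-iodo-3,5,7-trimethyldodeca-2,10-dienoate, via alkenylstannane 38 (not isolated)
Conditions: Bu3SnH, PdCl2(PPh3)2 (2 mol %), THF, 0 °C; then I2, CH2Cl2, 0 °C
Reagents that add atoms: iodine II
Why: Palladium-catalysed syn-hydrostannation should place tin on the methyl-bearing alkyne carbon, away from the branched propargylic centre, and iododestannylation retains the (E) geometry.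

Step 27
Reactants: 39 methyl (2E,5S,6R,7R,8R,9S,10E)-6-[(tert-butyldimethylsilyl)oxy]-9-{[(tert-butyldimethylsilyl)oxy]methyl}-8-hydroxy-11-iodo-3,5,7-trimethyldodeca-2,10-dienoate
Product: 40 (2E,5S,6R,7R,8R,9S,10E)-6-[(tert-butyldimethylsilyl)oxy]-9-{[(tert-butyldimethylsilyl)oxy]methyl}-8-hydroxy-11-iodo-3,5,7-trimethyldodeca-2,10-dienoic acid
Conditions: Me3SnOH (5 equiv), ClCH2CH2Cl, 80 °C; aq. KHSO4
Reagents that add atoms: trimethyltin hydroxide C[Sn](C)(C)O
Why: Tin-hydroxide ester hydrolysis is near neutral, so no free alkoxide forms at C8 and silyl migration from O6 or the C9 oxymethyl group should not occur.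

**Union and endgame**

Step 28
Reactants: 18 (5S,6S)-6-[(1E,3Z,5R,7E)-3-ethyl-5-methyl-8-(tributylstannyl)octa-1,3,7-trien-1-yl]-5-methyl-5,6-dihydro-2H-pyran-2-one and 40 (2E,5S,6R,7R,8R,9S,10E)-6-[(tert-butyldimethylsilyl)oxy]-9-{[(tert-butyldimethylsilyl)oxy]methyl}-8-hydroxy-11-iodo-3,5,7-trimethyldodeca-2,10-dienoic acid
Product: 41 (2E,5S,6R,7R,8R,9S,10E,12E,15R,16Z,18E)-6-[(tert-butyldimethylsilyl)oxy]-9-{[(tert-butyldimethylsilyl)oxy]methyl}-17-ethyl-8-hydroxy-3,5,7,11,15-pentamethyl-19-[(2S,3S)-3-methyl-6-oxo-3,6-dihydro-2H-pyran-2-yl]nonadeca-2,10,12,16,18-pentaenoic acid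
Conditions: Cu(O2C-2-thienyl) (CuTC, 3 equiv), NMP, 0 °C to rt
Reagents that add atoms: none
Why: A second Liebeskind coupling forms C11–C12 with retention at both alkenes, giving the (10E,12E)-diene without palladium or base in the presence of the lactone.

Step 29
Reactants: 41 (2E,5S,6R,7R,8R,9S,10E,12E,15R,16Z,18E)-6-[(tert-butyldimethylsilyl)oxy]-9-{[(tert-butyldimethylsilyl)oxy]methyl}-17-ethyl-8-hydroxy-3,5,7,11,15-pentamethyl-19-[(2S,3S)-3-methyl-6-oxo-3,6-dihydro-2H-pyran-2-yl]nonadeca-2,10,12,16,18-pentaenoic acid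
Product: 42 (2E,5S,6R,7S,9S,10E,12E,15R,16Z,18E)-6-[(tert-butyldimethylsilyl)oxy]-9-{[(tert-butyldimethylsilyl)oxy]methyl}-17-ethyl-3,5,7,11,15-pentamethyl-19-[(2S,3S)-3-methyl-6-oxo-3,6-dihydro-2H-pyran-2-yl]-8-oxononadeca-2,10,12,16,18-pentaenoic acid
Conditions: Dess–Martin periodinane, NaHCO3, CH2Cl2, 0 °C
Reagents that add atoms: none
Why: The C8 hydroxyl is the only free alcohol, and buffered Dess–Martin oxidation should give the ketone without epimerising the now labile C9 and C7 centres.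

Step 30
Reactants: 42 (2E,5S,6R,7S,9S,10E,12E,15R,16Z,18E)-6-[(tert-butyldimethylsilyl)oxy]-9-{[(tert-butyldimethylsilyl)oxy]methyl}-17-ethyl-3,5,7,11,15-pentamethyl-19-[(2S,3S)-3-methyl-6-oxo-3,6-dihydro-2H-pyran-2-yl]-8-oxononadeca-2,10,12,16,18-pentaenoic acid
Product: 43 kazusamycin A
Conditions: HF·pyridine, pyridine, THF, 0 °C to rt
Reagents that add atoms: none
Why: Buffered HF·pyridine cleaves both silyl ethers under mildly acidic conditions that should spare the β-hydroxy ketone, the C9 centre and the lactone.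

**Compound list**

1 | (S)-but-3-yn-2-ol | C#C[C@H](C)O | starting material
2 | (S)-but-3-yn-2-yl methanesulfonate | C#C[C@H](C)OS(C)(=O)=O | intermediate
3 | (M)-tributyl(buta-1,2-dien-1-yl)stannane | CC([H])=[C@]=C([H])[Sn](CCCC)(CCCC)CCCC | intermediate
4 | 2,2-dimethoxyacetaldehyde | COC(OC)C=O | starting material
5 | bromomagnesium (2R,3S)-1,1-dimethoxy-3-methylpent-4-yn-2-olate | COC(OC)[C@H](O[Mg]Br)[C@@H](C)C#C | intermediate
6 | bromomagnesium (2R,3S)-5-(bromomagnesio)-1,1-dimethoxy-3-methylpent-4-yn-2-olate | COC(OC)[C@H](O[Mg]Br)[C@@H](C)C#C[Mg]Br | intermediate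
7 | (4S,5R)-5-hydroxy-6,6-dimethoxy-4-methylhex-2-ynoic acid | COC(OC)[C@H](O)[C@@H](C)C#CC(=O)O | intermediate
8 | (2Z,4S,5R)-5-hydroxy-6,6-dimethoxy-4-methylhex-2-enoic acid | COC(OC)[C@H](O)[C@@H](C)/C=C\C(=O)O | intermediate
9 | (5S,6R)-6-(dimethoxymethyl)-5-methyl-5,6-dihydro-2H-pyran-2-one | COC(OC)[C@@H]1OC(=O)C=C[C@@H]1C | intermediate
10 | (2R,3S)-3-methyl-6-oxo-3,6-dihydro-2H-pyran-2-carbaldehyde | O=C[C@@H]1OC(=O)C=C[C@@H]1C | intermediate
11 | (5S,6R)-5-methyl-6-[(E)-2-(tributylstannyl)ethenyl]-5,6-dihydro-2H-pyran-2-one | CCCC[Sn](CCCC)(CCCC)/C=C/[C@@H]1OC(=O)C=C[C@@H]1C | intermediate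
12 | 3-methylidenedihydrofuran-2(3H)-one | C=C1CCOC1=O | starting material
13 | (R)-3-methyldihydrofuran-2(3H)-one | O=C1[C@H](C)CCO1 | intermediate
14 | (3R)-3-methyltetrahydrofuran-2-ol | OC1[C@H](C)CCO1 | intermediate
15 | (R,Z)-5-iodo-3-methylhept-4-en-1-ol | CCC(=C/[C@H](C)CCO)/I | intermediate
16 | (5S,6S)-6-[(1E,3Z,5R)-3-ethyl-7-hydroxy-5-methylhepta-1,3-dien-1-yl]-5-methyl-5,6-dihydro-2H-pyran-2-one | CCC(=C/[C@H](C)CCO)/C=C/[C@@H]1OC(=O)C=C[C@@H]1C | intermediate
17 | (3R,4Z,6E)-5-ethyl-3-methyl-7-[(2S,3S)-3-methyl-6-oxo-3,6-dihydro-2H-pyran-2-yl]hepta-4,6-dienal | CCC(=C/[C@H](C)CC=O)/C=C/[C@@H]1OC(=O)C=C[C@@H]1C | intermediate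
18 | (5S,6S)-6-[(1E,3Z,5R,7E)-3-ethyl-5-methyl-8-(tributylstannyl)octa-1,3,7-trien-1-yl]-5-methyl-5,6-dihydro-2H-pyran-2-one | CCC(=C/[C@H](C)C/C=C/[Sn](CCCC)(CCCC)CCCC)/C=C/[C@@H]1OC(=O)C=C[C@@H]1C | intermediate
19 | (R)-3-bromo-2-methylpropan-1-ol | OC[C@@H](C)CBr | starting material
20 | (R)-(3-bromo-2-methylpropoxy)(tert-butyl)dimethylsilane | CC(C)(C)[Si](C)(C)OC[C@@H](C)CBr | intermediate
21 | (S)-tert-butyldimethyl[(2-methylpent-4-yn-1-yl)oxy]silane | CC(C)(C)[Si](C)(C)OC[C@@H](C)CC#C | intermediate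
22 | [(1E,4S)-5-[(tert-butyldimethylsilyl)oxy]-2,4-dimethylpent-1-en-1-yl]dimethylalane | CC(C)(C)[Si](C)(C)OC[C@@H](C)C/C(C)=C/[Al](C)C | intermediate
23 | methyl (S,E)-6-[(tert-butyldimethylsilyl)oxy]-3,5-dimethylhex-2-enoate | CC(C)(C)[Si](C)(C)OC[C@@H](C)C/C(C)=C/C(=O)OC | intermediate
24 | methyl (S,E)-6-hydroxy-3,5-dimethylhex-2-enoate | OC[C@@H](C)C/C(C)=C/C(=O)OC | intermediate
25 | methyl (S,E)-3,5-dimethyl-6-oxohex-2-enoate | O=C[C@@H](C)C/C(C)=C/C(=O)OC | intermediate
26 | (S)-4-benzyl-3-propionyloxazolidin-2-one | CCC(=O)N1[C@@H](Cc2ccccc2)COC1=O | starting material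
27 | (S)-4-benzyl-3-[(Z)-1-(dibutylboranyloxy)prop-1-en-1-yl]oxazolidin-2-one | C/C=C(\OB(CCCC)CCCC)N1[C@@H](Cc2ccccc2)COC1=O | intermediate
28 | methyl (2E,5S,6R,7S)-8-[(S)-4-benzyl-2-oxooxazolidin-3-yl]-6-hydroxy-3,5,7-trimethyl-8-oxooct-2-enoate | O=C([C@@H](C)[C@H](O)[C@@H](C)C/C(C)=C/C(=O)OC)N1[C@@H](Cc2ccccc2)COC1=O | intermediate
29 | methyl (2E,5S,6R,7S)-8-[(S)-4-benzyl-2-oxooxazolidin-3-yl]-6-[(tert-butyldimethylsilyl)oxy]-3,5,7-trimethyl-8-oxooct-2-enoate | O=C([C@@H](C)[C@H](O[Si](C)(C)C(C)(C)C)[C@@H](C)C/C(C)=C/C(=O)OC)N1[C@@H](Cc2ccccc2)COC1=O | intermediate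
30 | methyl (2E,5S,6R,7R)-6-[(tert-butyldimethylsilyl)oxy]-8-hydroxy-3,5,7-trimethyloct-2-enoate | OC[C@@H](C)[C@H](O[Si](C)(C)C(C)(C)C)[C@@H](C)C/C(C)=C/C(=O)OC | intermediate
31 | methyl (2E,5S,6R,7S)-6-[(tert-butyldimethylsilyl)oxy]-3,5,7-trimethyl-8-oxooct-2-enoate | O=C[C@@H](C)[C@H](O[Si](C)(C)C(C)(C)C)[C@@H](C)C/C(C)=C/C(=O)OC | intermediate
32 | ethyl 2-[(tert-butyldimethylsilyl)oxy]acetate | CCOC(=O)CO[Si](C)(C)C(C)(C)C | starting material
33 | 1-[(tert-butyldimethylsilyl)oxy]pent-3-yn-2-one | CC#CC(=O)CO[Si](C)(C)C(C)(C)C | intermediate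
34 | (R)-1-[(tert-butyldimethylsilyl)oxy]pent-3-yn-2-ol | CC#C[C@@H](O)CO[Si](C)(C)C(C)(C)C | intermediate
35 | (R)-1-[(tert-butyldimethylsilyl)oxy]pent-3-yn-2-yl methanesulfonate | CC#C[C@@H](OS(C)(=O)=O)CO[Si](C)(C)C(C)(C)C | intermediate
36 | (M)-{5-[(tert-butyldimethylsilyl)oxy]penta-2,3-dien-2-yl}(ethyl)zinc | CC([Zn]CC)=[C@@]=C([H])CO[Si](C)(C)C(C)(C)C | intermediate
37 | methyl (2E,5S,6R,7R,8R,9S)-6-[(tert-butyldimethylsilyl)oxy]-9-{[(tert-butyldimethylsilyl)oxy]methyl}-8-hydroxy-3,5,7-trimethyldodec-2-en-10-ynoate | CC#C[C@@H](CO[Si](C)(C)C(C)(C)C)[C@@H](O)[C@@H](C)[C@H](O[Si](C)(C)C(C)(C)C)[C@@H](C)C/C(C)=C/C(=O)OC | intermediate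
38 | methyl (2E,5S,6R,7R,8R,9S,10E)-6-[(tert-butyldimethylsilyl)oxy]-9-{[(tert-butyldimethylsilyl)oxy]methyl}-8-hydroxy-3,5,7-trimethyl-11-(tributylstannyl)dodeca-2,10-dienoate | CCCC[Sn](CCCC)(CCCC)/C(C)=C/[C@@H](CO[Si](C)(C)C(C)(C)C)[C@@H](O)[C@@H](C)[C@H](O[Si](C)(C)C(C)(C)C)[C@@H](C)C/C(C)=C/C(=O)OC | intermediate
39 | methyl (2E,5S,6R,7R,8R,9S,10E)-6-[(tert-butyldimethylsilyl)oxy]-9-{[(tert-butyldimethylsilyl)oxy]methyl}-8-hydroxy-11-iodo-3,5,7-trimethyldodeca-2,10-dienoate | I/C(C)=C/[C@@H](CO[Si](C)(C)C(C)(C)C)[C@@H](O)[C@@H](C)[C@H](O[Si](C)(C)C(C)(C)C)[C@@H](C)C/C(C)=C/C(=O)OC | intermediate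
40 | (2E,5S,6R,7R,8R,9S,10E)-6-[(tert-butyldimethylsilyl)oxy]-9-{[(tert-butyldimethylsilyl)oxy]methyl}-8-hydroxy-11-iodo-3,5,7-trimethyldodeca-2,10-dienoic acid | I/C(C)=C/[C@@H](CO[Si](C)(C)C(C)(C)C)[C@@H](O)[C@@H](C)[C@H](O[Si](C)(C)C(C)(C)C)[C@@H](C)C/C(C)=C/C(=O)O | intermediate
41 | (2E,5S,6R,7R,8R,9S,10E,12E,15R,16Z,18E)-6-[(tert-butyldimethylsilyl)oxy]-9-{[(tert-butyldimethylsilyl)oxy]methyl}-17-ethyl-8-hydroxy-3,5,7,11,15-pentamethyl-19-[(2S,3S)-3-methyl-6-oxo-3,6-dihydro-2H-pyran-2-yl]nonadeca-2,10,12,16,18-pentaenoic acid | CCC(=C/[C@H](C)C/C=C/C(C)=C/[C@@H](CO[Si](C)(C)C(C)(C)C)[C@@H](O)[C@@H](C)[C@H](O[Si](C)(C)C(C)(C)C)[C@@H](C)C/C(C)=C/C(=O)O)/C=C/[C@@H]1OC(=O)C=C[C@@H]1C | intermediate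
42 | (2E,5S,6R,7S,9S,10E,12E,15R,16Z,18E)-6-[(tert-butyldimethylsilyl)oxy]-9-{[(tert-butyldimethylsilyl)oxy]methyl}-17-ethyl-3,5,7,11,15-pentamethyl-19-[(2S,3S)-3-methyl-6-oxo-3,6-dihydro-2H-pyran-2-yl]-8-oxononadeca-2,10,12,16,18-pentaenoic acid | CCC(=C/[C@H](C)C/C=C/C(C)=C/[C@@H](CO[Si](C)(C)C(C)(C)C)C(=O)[C@@H](C)[C@H](O[Si](C)(C)C(C)(C)C)[C@@H](C)C/C(C)=C/C(=O)O)/C=C/[C@@H]1OC(=O)C=C[C@@H]1C | intermediate
43 | kazusamycin A, (2E,5S,6R,7S,9S,10E,12E,15R,16Z,18E)-17-ethyl-6-hydroxy-9-(hydroxymethyl)-3,5,7,11,15-pentamethyl-19-[(2S,3S)-3-methyl-6-oxo-3,6-dihydro-2H-pyran-2-yl]-8-oxononadeca-2,10,12,16,18-pentaenoic acid | CCC(=C/[C@H](C)C/C=C/C(C)=C/[C@@H](CO)C(=O)[C@@H](C)[C@H](O)[C@@H](C)C/C(C)=C/C(=O)O)/C=C/[C@@H]1OC(=O)C=C[C@@H]1C | target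

**Step count and risks**

Total step count: 30. Longest linear sequence: 15 steps (steps 13–21 and 25–30, from 19).

Steps most likely to fail:

Step 3. The syn topicity of the open SE2′ transition state may erode, and metallation and carboxylation of the alkyne may stay incomplete in the mixed CH2Cl2–THF medium that still holds tin and magnesium salts. The fallback sets out from aldehyde 4 and builds the ring by olefin metathesis instead. Reagent-controlled (Z)-crotylboration with the matched enantiomer of (Z)-crotyl-B(Ipc)2 should give (2R,3S)-1,1-dimethoxy-3-methylpent-4-en-2-ol F1. Acryloyl chloride and Et3N should convert it into (2R,3S)-1,1-dimethoxy-3-methylpent-4-en-2-yl prop-2-enoate F2. Ring-closing metathesis with the second-generation Grubbs catalyst then returns to the route at lactone 9.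

Step 9. The lactol may open only sluggishly toward the basic iodo-ylide, and the Z geometry or the C15 centre may suffer through enolisation of the transient aldehyde. The fallback sets out from lactol 14 and fixes the geometry by cross-coupling instead of olefination. Dibromo-olefination (CBr4, PPh3, Et3N) should give (R)-5,5-dibromo-3-methylpent-4-en-1-ol F3. Trans-selective Negishi monoethylation (Et2Zn, PdCl2(DPEphos), THF) should give (R,Z)-5-bromo-3-methylhept-4-en-1-ol F4. Copper-catalysed bromide–iodide exchange (NaI, CuI, trans-N,N′-dimethylcyclohexane-1,2-diamine, dioxane) then returns to the route at iodide 15.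

Step 28. The free carboxylic acid of 40 may protodestannylate 18 before transmetalation to copper, and the hindered 2-iodoalkene may couple slowly. The fallback sets out from aldehyde 17 and replaces tin and copper by boron and palladium. Takai–Utimoto olefination (CrCl2, Cl2CHB(pin), LiI, THF) should give (5S,6S)-6-[(1E,3Z,5R,7E)-3-ethyl-5-methyl-8-(4,4,5,5-tetramethyl-1,3,2-dioxaborolan-2-yl)octa-1,3,7-trien-1-yl]-5-methyl-5,6-dihydro-2H-pyran-2-one F5. A fast Suzuki–Miyaura coupling with 40 (Pd(PPh3)4, TlOEt, THF–H2O, rt) then returns to the route at seco-acid 41.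

Further compounds
F1 | step 3 | (2R,3S)-1,1-dimethoxy-3-methylpent-4-en-2-ol | COC(OC)[C@H](O)[C@@H](C)C=C
F2 | step 3 | (2R,3S)-1,1-dimethoxy-3-methylpent-4-en-2-yl prop-2-enoate | COC(OC)[C@H](OC(=O)C=C)[C@@H](C)C=C
F3 | step 9 | (R)-5,5-dibromo-3-methylpent-4-en-1-ol | BrC(Br)=C[C@H](C)CCO
F4 | step 9 | (R,Z)-5-bromo-3-methylhept-4-en-1-ol | CCC(=C/[C@H](C)CCO)/Br
F5 | step 28 | (5S,6S)-6-[(1E,3Z,5R,7E)-3-ethyl-5-methyl-8-(4,4,5,5-tetramethyl-1,3,2-dioxaborolan-2-yl)octa-1,3,7-trien-1-yl]-5-methyl-5,6-dihydro-2H-pyran-2-one | CCC(=C/[C@H](C)C/C=C/B1OC(C)(C)C(C)(C)O1)/C=C/[C@@H]1OC(=O)C=C[C@@H]1C
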